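**Plan**

Atom labels follow the target ring: C1 (CMe, chlorovinyl Cα=Cβ), C2 (CH2), C3 (CCl, CH2Br), C4 (CHBr), C5 (CH2), C6 (CHCl); the cyclopentane intermediates contain C1, C2, C4, C5 and C6.
Retrosynthesis: C6–Cl and C4–Br are cut first (each to a C–O bond of opposite configuration, C4 then to a ketone), next the ring bond C2–C3 together with CH2–Br, which contracts the ring to a cyclopentanol, then C3–C4, Cα=Cβ, C1–Cα and C1–CH3.
Forward: the five-membered ring is bought, CH3 and vinyl are added to C1, vinyl is turned into (E)-chlorovinyl, 1-chlorovinyl is added to C4, and the cyclohexane (the only ring formed) arises in step 7 by one-carbon ring enlargement; two substitutions finish.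
Enabling feature: C3 carries Cl and CH2Br and lies between the ring methylene C2 and C4, which can be a carbonyl; the unit C2–C3(Cl)(CH2Br)–C4(=O) of the six-membered ring is what Br+ and a shift of C2 make from a cyclopentanol whose carbinol carbon C4 bears a 1-chlorovinyl group.
Stereochemistry: C6 is bought (S) and inverted at the end; C1 and the C4 carbinol are set anti to the C6 silyloxy group; C3 is relayed from the carbinol in step 7; C4 comes from equatorial hydride attack followed by inversion; the alkene from an E-selective chloroolefination.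

Key step: step 7

Assumption: (S)-4-(tert-butyldimethylsilyloxy)cyclopent-2-en-1-one (1) is taken as a purchasable building block; both antipodes derive from enzymatic desymmetrisation of cis-cyclopent-4-ene-1,3-diol.

**Route**

Step 1
Reactants: 1 (4S)-4-[(tert-butyldimethylsilyl)oxy]cyclopent-2-en-1-one; 2 methylmagnesium bromide
Product: 3 (3S,4S)-4-[(tert-butyldimethylsilyl)oxy]-3-methyl-1-[(trimethylsilyl)oxy]cyclopent-1-ene (methyl trans to OTBS), used crude
Conditions: CuBr·SMe2 (10 mol %), TMSCl, HMPA, THF, −78 °C; Et3N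
Reagents that add atoms: methylmagnesium bromide, C[Mg]Br; chlorotrimethylsilane, C[Si](C)(C)Cl
Why: Copper-catalysed Grignard conjugate addition with in situ silylation is standard for 4-silyloxycyclopentenones: methyl adds to C1 anti to the neighbouring OTBS group (a centre flattened again in step 2), and the enolate is trapped as its silyl ether before it can equilibrate and eliminate the silyloxy group.

Step 2
Reactants: 3 (3S,4S)-4-[(tert-butyldimethylsilyl)oxy]-3-methyl-1-[(trimethylsilyl)oxy]cyclopent-1-ene
Product: 4 (4S)-4-[(tert-butyldimethylsilyl)oxy]-3-methylcyclopent-2-en-1-one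
Conditions: Pd(OAc)2 (10 mol %), O2 (1 atm), DMSO, 40 °C
Reagents that add atoms: none
Why: In this Saegusa–Ito oxidation the palladium(II) enolate formed at C2 undergoes β-hydride elimination towards C1, so the enone is reinstated regiospecifically with the methyl group on the double bond and the C6 stereocentre is not touched.

Step 3
Reactants: 4 (4S)-4-[(tert-butyldimethylsilyl)oxy]-3-methylcyclopent-2-en-1-one; 5 vinylmagnesium bromide
Product: 7 (3R,4S)-4-[(tert-butyldimethylsilyl)oxy]-3-ethenyl-3-methylcyclopentan-1-one, via trimethylsilyl enol ether 6 (not isolated)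
Conditions: CuBr·SMe2 (20 mol %), TMSCl, HMPA, THF, −78 → −40 °C; then 1 M HCl, THF, 0 °C
Reagents that add atoms: vinylmagnesium bromide, C=C[Mg]Br
Why: TMSCl-accelerated copper-catalysed 1,4-addition builds the quaternary centre C1 with vinyl entering anti to the adjacent OTBS group (vinyl trans, methyl cis to OTBS), a facial preference well established for 4-silyloxycyclopentenones, and brief dilute acid cleaves only the trimethylsilyl enol ether.

Step 4
Reactants: 7 (3R,4S)-4-[(tert-butyldimethylsilyl)oxy]-3-ethenyl-3-methylcyclopentan-1-one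
Product: 9 (1S,2S)-2-[(tert-butyldimethylsilyl)oxy]-1-methyl-4-oxocyclopentane-1-carbaldehyde, via secondary ozonide 8 (not isolated)
Conditions: O3, CH2Cl2, −78 °C; then PPh3, −78 → 23 °C
Reagents that add atoms: ozone, [O-][O+]=O
Why: Ozonolysis with reductive work-up cleaves the only C=C bond to a non-enolisable neopentyl aldehyde without affecting the ketone, the silyl ether or the stereocentres.

Step 5
Reactants: 9 (1S,2S)-2-[(tert-butyldimethylsilyl)oxy]-1-methyl-4-oxocyclopentane-1-carbaldehyde; 10 chloroform
Product: 11 (3R,4S)-4-[(tert-butyldimethylsilyl)oxy]-3-[(E)-2-chloroethenyl]-3-methylcyclopentan-1-one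
Conditions: CrCl2 (6 equiv), THF, 65 °C
Reagents that add atoms: chloroform, ClC(Cl)Cl
Why: In the Takai–Utimoto chloroolefination the gem-dichromium reagent from CHCl3 and CrCl2 adds to the aldehyde and eliminates to the (E)-chloroalkene, while the much less reactive ketone is left alone.

Step 6
Reactants: 11 (3R,4S)-4-[(tert-butyldimethylsilyl)oxy]-3-[(E)-2-chloroethenyl]-3-methylcyclopentan-1-one; 12 chloroethene
Product: 13 (1S,3R,4S)-4-[(tert-butyldimethylsilyl)oxy]-1-(1-chloroethenyl)-3-[(E)-2-chloroethenyl]-3-methylcyclopentan-1-ol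
Conditions: 12 (excess), s-BuLi, THF/Et2O/pentane 4:1:1, −110 °C; then 11, −110 → −90 °C; AcOH
Reagents that add atoms: chloroethene, C=CCl
Why: 1,2-Addition of 1-chlorovinyllithium (α-lithiated vinyl chloride) to the ketone is fast at −110 °C, below the temperature at which the carbenoid decomposes or the β-silyloxy ketone enolises, and the nucleophile should approach from the face opposite the C6 silyloxy and cis C1 methyl groups, which sets the C4 carbinol with hydroxyl trans and 1-chlorovinyl cis to the C1 chlorovinyl group.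

Step 7
Reactants: 13 (1S,3R,4S)-4-[(tert-butyldimethylsilyl)oxy]-1-(1-chloroethenyl)-3-[(E)-2-chloroethenyl]-3-methylcyclopentan-1-ol; 14 N-bromosuccinimide
Product: 15 (2R,4R,5S)-2-(bromomethyl)-5-[(tert-butyldimethylsilyl)oxy]-2-chloro-4-[(E)-2-chloroethenyl]-4-methylcyclohexan-1-one
Conditions: NBS (1.05 equiv), (CF3)2CHOH/CH2Cl2 1:4, −40 → 0 °C, dark
Reagents that add atoms: N-bromosuccinimide, O=C1CCC(=O)N1Br
Why: Proposed new method: NBS, activated by hydrogen bonding to the fluorinated alcohol, transfers Br+ to the terminal CH2 of the 1-chlorovinyl group while the ring bond C4–C2, antiperiplanar to the forming C–Br bond, shifts to C3, so that C2–C3 and CH2–Br form, C2–C4 breaks and the carbinol carbon C4 becomes the ketone. The closest known reaction type is the halonium-triggered semipinacol ring expansion of 1-alkenylcycloalkanols, routine for cyclobutanols; a 1-chlorovinyl terminus and a five-to-six enlargement have no model, and the chlorine lone pair together with the hydroxyl push is relied on to compensate for the small strain relief. The cyclohexanone ring arises by a 1,2-shift within the existing ring (one-carbon ring expansion), not by a cyclisation, so no exo or endo mode applies. The new stereocentre C3 is controlled by the C4 carbinol configuration through the rotamer of the bridged transition state: the CH2 terminus that takes up bromine lies outside the ring next to the hydroxyl, and the smaller chlorine, anti to the C–O dipole, points inward over C5–C6, whose upper face carries only hydrogen, which places chlorine cis to the C1 chlorovinyl group. The step needs migration of C2 rather than C5 and attack on the 1,1-disubstituted rather than the (E)-1,2-disubstituted chloroalkene: C5 is inductively deactivated by the β-silyloxy group and its shift would press the inward vinyl substituent against the cis chlorovinyl group at C1, and only the 1,1-disubstituted alkene leads to a tertiary cation assisted by chlorine and oxygen.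

Step 8
Reactants: 15 (2R,4R,5S)-2-(bromomethyl)-5-[(tert-butyldimethylsilyl)oxy]-2-chloro-4-[(E)-2-chloroethenyl]-4-methylcyclohexan-1-one
Product: 16 (1R,2R,4R,5S)-2-(bromomethyl)-5-[(tert-butyldimethylsilyl)oxy]-2-chloro-4-[(E)-2-chloroethenyl]-4-methylcyclohexan-1-ol
Conditions: L-Selectride, THF, −78 → −40 °C; AcOH at −78 °C, no basic work-up
Reagents that add atoms: none
Why: In this bulky trialkylborohydride reduction of a cyclohexanone, hydride should attack C4 equatorially from the upper face, because in the chair with CH3 and CH2Br equatorial the axial trajectory is closed by the syn-axial C6 silyloxy group; this gives the axial alcohol trans to the C3 chlorine, and the cold acidic quench keeps the trans-chlorohydrin alkoxide from closing to an epoxide.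

Step 9
Reactants: 16 (1R,2R,4R,5S)-2-(bromomethyl)-5-[(tert-butyldimethylsilyl)oxy]-2-chloro-4-[(E)-2-chloroethenyl]-4-methylcyclohexan-1-ol; 17 tetrabutylammonium bromide
Product: 19 tert-butyl{[(1S,2R,4S,5S)-5-bromo-4-(bromomethyl)-4-chloro-2-[(E)-2-chloroethenyl]-2-methylcyclohexyl]oxy}dimethylsilane, via C4 triflate 18 (not isolated)
Conditions: Tf2O, 2,6-lutidine, CH2Cl2, −40 → 0 °C; then Bu4NBr, toluene, 0 → 40 °C
Reagents that add atoms: tetrabutylammonium bromide, CCCC[N+](CCCC)(CCCC)CCCC.[Br-]
Why: Triflation followed by SN2 displacement with bromide inverts the axial C4 alcohol to the equatorial bromide cis to the C3 chlorine, the two β-halogens at C3 disfavouring ionisation and skeletal shifts and the weakly basic bromide salt in a non-polar medium favouring substitution over E2.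

Step 10
Reactants: 19 tert-butyl{[(1S,2R,4S,5S)-5-bromo-4-(bromomethyl)-4-chloro-2-[(E)-2-chloroethenyl]-2-methylcyclohexyl]oxy}dimethylsilane
Product: 20 (1S,2R,4S,5S)-5-bromo-4-(bromomethyl)-4-chloro-2-[(E)-2-chloroethenyl]-2-methylcyclohexan-1-ol
Conditions: HF·pyridine, THF, 0 → 23 °C
Reagents that add atoms: none
Why: Acidic fluoride cleaves the Si–O bond, driven by Si–F bond formation, without the basic conditions that could eliminate or displace the alkyl halides.

Step 11
Reactants: 20 (1S,2R,4S,5S)-5-bromo-4-(bromomethyl)-4-chloro-2-[(E)-2-chloroethenyl]-2-methylcyclohexan-1-ol; 21 tetrabutylammonium chloride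
Product: 23 (1S,2S,4R,5R)-2-bromo-1-(bromomethyl)-1,4-dichloro-5-[(E)-2-chloroethenyl]-5-methylcyclohexane, via C6 triflate 22 (not isolated)
Conditions: Tf2O, 2,6-lutidine, CH2Cl2, −40 °C; then Bu4NCl (1.5 equiv), −40 → 23 °C
Reagents that add atoms: tetrabutylammonium chloride, CCCC[N+](CCCC)(CCCC)CCCC.[Cl-]
Why: Triflation followed by SN2 displacement with chloride inverts the axial C6 alcohol to the equatorial chloride cis to the chlorovinyl group, the triflate being so much more reactive than the secondary and neopentyl primary bromides that halide exchange there should not compete at low temperature.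

**Compound list**

1 | (4S)-4-[(tert-butyldimethylsilyl)oxy]cyclopent-2-en-1-one | O=C1C=C[C@@H](O[Si](C)(C)C(C)(C)C)C1 | starting material
2 | methylmagnesium bromide | C[Mg]Br | starting material
3 | (3S,4S)-4-[(tert-butyldimethylsilyl)oxy]-3-methyl-1-[(trimethylsilyl)oxy]cyclopent-1-ene (methyl trans to OTBS) | C[Si](C)(C)OC1=C[C@H](C)[C@@H](O[Si](C)(C)C(C)(C)C)C1 | intermediate
4 | (4S)-4-[(tert-butyldimethylsilyl)oxy]-3-methylcyclopent-2-en-1-one | O=C1C=C(C)[C@@H](O[Si](C)(C)C(C)(C)C)C1 | intermediate
5 | vinylmagnesium bromide | C=C[Mg]Br | starting material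
6 | (3S,4S)-4-[(tert-butyldimethylsilyl)oxy]-3-ethenyl-3-methyl-1-[(trimethylsilyl)oxy]cyclopent-1-ene (vinyl trans to OTBS) | C[Si](C)(C)OC1=C[C@](C)(C=C)[C@@H](O[Si](C)(C)C(C)(C)C)C1 | intermediate (not isolated)
7 | (3R,4S)-4-[(tert-butyldimethylsilyl)oxy]-3-ethenyl-3-methylcyclopentan-1-one | O=C1C[C@](C)(C=C)[C@@H](O[Si](C)(C)C(C)(C)C)C1 | intermediate
8 | (3S,4S)-4-[(tert-butyldimethylsilyl)oxy]-3-methyl-3-(1,2,4-trioxolan-3-yl)cyclopentan-1-one (secondary ozonide, both epimers at the trioxolane carbon) | O=C1C[C@](C)(C2OCOO2)[C@@H](O[Si](C)(C)C(C)(C)C)C1 | intermediate (not isolated)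
9 | (1S,2S)-2-[(tert-butyldimethylsilyl)oxy]-1-methyl-4-oxocyclopentane-1-carbaldehyde | O=C1C[C@](C)(C=O)[C@@H](O[Si](C)(C)C(C)(C)C)C1 | intermediate
10 | chloroform | ClC(Cl)Cl | starting material
11 | (3R,4S)-4-[(tert-butyldimethylsilyl)oxy]-3-[(E)-2-chloroethenyl]-3-methylcyclopentan-1-one | O=C1C[C@](C)(/C=C/Cl)[C@@H](O[Si](C)(C)C(C)(C)C)C1 | intermediate
12 | chloroethene | C=CCl | starting material
13 | (1S,3R,4S)-4-[(tert-butyldimethylsilyl)oxy]-1-(1-chloroethenyl)-3-[(E)-2-chloroethenyl]-3-methylcyclopentan-1-ol (the two chlorovinyl groups cis, OH and OTBS trans to them) | C[C@]1(/C=C/Cl)C[C@@](O)(C(Cl)=C)C[C@@H]1O[Si](C)(C)C(C)(C)C | intermediate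
14 | N-bromosuccinimide | O=C1CCC(=O)N1Br | starting material
15 | (2R,4R,5S)-2-(bromomethyl)-5-[(tert-butyldimethylsilyl)oxy]-2-chloro-4-[(E)-2-chloroethenyl]-4-methylcyclohexan-1-one | C[C@]1(/C=C/Cl)C[C@](Cl)(CBr)C(=O)C[C@@H]1O[Si](C)(C)C(C)(C)C | intermediate
16 | (1R,2R,4R,5S)-2-(bromomethyl)-5-[(tert-butyldimethylsilyl)oxy]-2-chloro-4-[(E)-2-chloroethenyl]-4-methylcyclohexan-1-ol | C[C@]1(/C=C/Cl)C[C@](Cl)(CBr)[C@H](O)C[C@@H]1O[Si](C)(C)C(C)(C)C | intermediate
17 | tetrabutylammonium bromide | CCCC[N+](CCCC)(CCCC)CCCC.[Br-] | starting material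
18 | (1R,2R,4R,5S)-2-(bromomethyl)-5-[(tert-butyldimethylsilyl)oxy]-2-chloro-4-[(E)-2-chloroethenyl]-4-methylcyclohexyl trifluoromethanesulfonate | C[C@]1(/C=C/Cl)C[C@](Cl)(CBr)[C@H](OS(=O)(=O)C(F)(F)F)C[C@@H]1O[Si](C)(C)C(C)(C)C | intermediate (not isolated)
19 | tert-butyl{[(1S,2R,4S,5S)-5-bromo-4-(bromomethyl)-4-chloro-2-[(E)-2-chloroethenyl]-2-methylcyclohexyl]oxy}dimethylsilane | C[C@]1(/C=C/Cl)C[C@](Cl)(CBr)[C@@H](Br)C[C@@H]1O[Si](C)(C)C(C)(C)C | intermediate
20 | (1S,2R,4S,5S)-5-bromo-4-(bromomethyl)-4-chloro-2-[(E)-2-chloroethenyl]-2-methylcyclohexan-1-ol | C[C@]1(/C=C/Cl)C[C@](Cl)(CBr)[C@@H](Br)C[C@@H]1O | intermediate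
21 | tetrabutylammonium chloride | CCCC[N+](CCCC)(CCCC)CCCC.[Cl-] | starting material
22 | (1S,2R,4S,5S)-5-bromo-4-(bromomethyl)-4-chloro-2-[(E)-2-chloroethenyl]-2-methylcyclohexyl trifluoromethanesulfonate | C[C@]1(/C=C/Cl)C[C@](Cl)(CBr)[C@@H](Br)C[C@@H]1OS(=O)(=O)C(F)(F)F | intermediate (not isolated)
23 | (1S,2S,4R,5R)-2-bromo-1-(bromomethyl)-1,4-dichloro-5-[(E)-2-chloroethenyl]-5-methylcyclohexane (chlorovinyl, C3–Cl, C4–Br and C6–Cl all cis) | C[C@]1(/C=C/Cl)C[C@](Cl)(CBr)[C@@H](Br)C[C@H]1Cl | target

**Count and risks**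

Total steps: 11. Longest linear sequence: 11 steps (1 → 23).

Steps most likely to fail:

1. Step 7 (new method). The cation may be captured by the hydroxyl (epoxide or bromomethyl ketone formation) instead of triggering the C–C shift, C5 may migrate in place of C2, Br+ may attack the other chloroalkene, or facial control at C3 may be lost.
Fallback (known reactions only; the regiochemistry of ring enlargement is fixed by the enol ether): the route leaves at enol silane 6, isolated instead of hydrolysed, and rejoins at ketone 15. Dichlorocarbene (Cl3CCO2Na, DME, reflux) cyclopropanates the electron-rich enol double bond to the dichlorocarbene adduct F1. On heating in toluene this opens with loss of Me3SiCl to the ring-enlarged 2-chlorocyclohexenone F2, in which C3 has entered between C4 and C2 and already carries its chlorine. Ozonolysis of the vinyl group (O3; PPh3) passes through the ozonide F3 to the aldehyde F4, and chloroolefination as in step 5 gives the chlorovinyl chloroenone F5. Rhodium-catalysed 1,4-hydrosilylation (Et3SiH, RhCl(PPh3)3) gives the triethylsilyl enol ether F6. A Mukaiyama aldol reaction with aqueous formaldehyde (Yb(OTf)3, THF) gives the hydroxymethyl chloro ketone F7; its C3 epimers would have to be separated, because the substrate control of step 7 is given up. An Appel reaction (CBr4, PPh3) on the isomer with CH2OH trans to the C1 chlorovinyl group then gives 15.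

2. Step 9. E2 towards C5 through the antiperiplanar axial hydrogen, participation of the antiperiplanar C3 chlorine (retention or chlorine shift), or sluggish substitution at the neopentyl-type carbon may prevail over inversion.
Fallback: it sets out from triflate 18 and comes back at bromide 19, and it forms the C–Br bond by radical atom transfer instead of by inversion. Potassium O-ethyl xanthate (acetone, 0 → 23 °C), a soft and weakly basic sulfur nucleophile, displaces the triflate to give the S-alkyl xanthate F8. Radical xanthate-to-bromide exchange (ethyl 2-bromo-2-methylpropanoate, dilauroyl peroxide, chlorobenzene, reflux) then passes through the C4 radical, which should take up bromine from the upper face because the lower one is shielded by the syn-axial silyloxy group. The exchange is stereoconvergent, so the configuration of the xanthate does not matter.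

3. Step 11. Ionisation of the neopentyl triflate with participation or 1,2-shift of the antiperiplanar chlorovinyl group, E2 towards C5, or chloride–bromide exchange at C4 or CH2Br may compete with inversion.

Further compounds
F1 | step 7 | tert-butyl{[6,6-dichloro-4-ethenyl-4-methyl-1-[(trimethylsilyl)oxy]bicyclo[3.1.0]hexan-3-yl]oxy}dimethylsilane (C3 and C4 as in 6, cyclopropane carbons as a mixture) | C[Si](C)(C)OC12C([C@](C)(C=C)[C@@H](O[Si](C)(C)C(C)(C)C)C1)C2(Cl)Cl
F2 | step 7 | (4S,5S)-5-[(tert-butyldimethylsilyl)oxy]-2-chloro-4-ethenyl-4-methylcyclohex-2-en-1-one | O=C1C(Cl)=C[C@](C)(C=C)[C@@H](O[Si](C)(C)C(C)(C)C)C1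
F3 | step 7 | (4S,5S)-5-[(tert-butyldimethylsilyl)oxy]-2-chloro-4-methyl-4-(1,2,4-trioxolan-3-yl)cyclohex-2-en-1-one (both epimers at the trioxolane carbon) | O=C1C(Cl)=C[C@](C)(C2OCOO2)[C@@H](O[Si](C)(C)C(C)(C)C)C1
F4 | step 7 | (1S,6S)-6-[(tert-butyldimethylsilyl)oxy]-3-chloro-1-methyl-4-oxocyclohex-2-ene-1-carbaldehyde | O=C1C(Cl)=C[C@](C)(C=O)[C@@H](O[Si](C)(C)C(C)(C)C)C1
F5 | step 7 | (4S,5S)-5-[(tert-butyldimethylsilyl)oxy]-2-chloro-4-[(E)-2-chloroethenyl]-4-methylcyclohex-2-en-1-one | O=C1C(Cl)=C[C@](C)(/C=C/Cl)[C@@H](O[Si](C)(C)C(C)(C)C)C1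
F6 | step 7 | (4R,5S)-5-[(tert-butyldimethylsilyl)oxy]-2-chloro-4-[(E)-2-chloroethenyl]-4-methyl-1-[(triethylsilyl)oxy]cyclohex-1-ene | CC[Si](CC)(CC)OC1=C(Cl)C[C@](C)(/C=C/Cl)[C@@H](O[Si](C)(C)C(C)(C)C)C1
F7 | step 7 | (2S,4R,5S)-5-[(tert-butyldimethylsilyl)oxy]-2-chloro-4-[(E)-2-chloroethenyl]-2-(hydroxymethyl)-4-methylcyclohexan-1-one | C[C@]1(/C=C/Cl)C[C@](Cl)(CO)C(=O)C[C@@H]1O[Si](C)(C)C(C)(C)C
F8 | step 9 | O-ethyl S-[(1S,2R,4R,5S)-2-(bromomethyl)-5-[(tert-butyldimethylsilyl)oxy]-2-chloro-4-[(E)-2-chloroethenyl]-4-methylcyclohexyl] carbonodithioate | C[C@]1(/C=C/Cl)C[C@](Cl)(CBr)[C@@H](SC(=S)OCC)C[C@@H]1O[Si](C)(C)C(C)(C)C
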